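**Retrosynthetic overview**
1. The target is (4S,5S)-4-hydroxy-3-methyl-5-geranylgeranylcyclohex-2-en-1-one. The plan rests on the 1,4-dioxygenated ene of its only ring: the C1 carbonyl oxygen and the C4 hydroxyl sit at the two ends of the C2=C3(CH3) alkene, and C4 adjoins the chain-bearing C5 stereocentre (OH and chain cis).
2. C1=O is traced to a C1 carbinol (selective allylic oxidation), and the C1–O/C4–O pair to the C1=C2–C3(CH3)=C4 diene by palladium-catalysed cis-1,4-diacetoxylation, which forms two C–O bonds and closes no ring.
3. The diene comes from (5R)-3-methyl-5-geranylgeranylcyclohex-2-enone through its through-conjugated dienyl triflate and reduction of the C–OTf bond.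
4. The enone ring, the only ring and the only ring-forming event, is closed by an amine-catalysed desymmetrising aldol condensation of achiral 4-geranylgeranylheptane-2,6-dione, which sets C5.
5. The diketone is unmasked by Birch reduction and hydrolysis of 2,6-dimethyl-4-geranylgeranylpyridine, assembled from 4-bromo-2,6-dimethylpyridine and geranylgeranyl bromide.

Key step: step 7

Notation: GG = geranylgeranyl = (2E,6E,10E)-3,7,11,15-tetramethylhexadeca-2,6,10,14-tetraen-1-yl; ring atoms carry the target numbering throughout (C1 carbonyl carbon, C2, C3 methyl-bearing, C4 carbinol, C5 chain-bearing, C6).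

Assumption: the sense of induction of the cinchona primary amine in step 4 is taken as written (quinidine-derived amine giving the 5R enone); if it proves opposite, the quinine-derived pseudo-enantiomer is used instead.

**Step 1**
Reactants: 1 (2E,6E,10E)-geranylgeraniol
Product: 2 (2E,6E,10E)-geranylgeranyl bromide
Conditions: PBr3, Et2O, –10 to 0 °C
Reagents that add atoms: phosphorus tribromide, BrP(Br)Br
Why: Bromination of a primary allylic alcohol through its bromophosphite with SN2 displacement by bromide; at low temperature in ether neither allylic transposition nor E/Z scrambling of the C2=C3 alkene is expected.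

**Step 2**
Reactants: 3 4-bromo-2,6-dimethylpyridine; 2 geranylgeranyl bromide
Product: 5 2,6-dimethyl-4-GG-pyridine, via pyridylmagnesium chloride 4 (not isolated)
Conditions: 3, iPrMgCl·LiCl, THF, 0 °C to rt; then CuBr·SMe2 (10 mol%), 2, –30 to 0 °C
Reagents that add atoms: none
Why: Bromine–magnesium exchange gives the 4-pyridyl Grignard reagent, and copper-catalysed Grignard allylation then substitutes the primary allylic bromide in the SN2 sense with the E geometry kept, because attack at the γ-carbon would build a quaternary benzylic-type centre.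

**Step 3**
Reactants: 5 2,6-dimethyl-4-GG-pyridine
Product: 7 4-GG-heptane-2,6-dione, via 1,4-dihydropyridine 6 (not isolated)
Conditions: Na, NH3(l), EtOH, THF, –78 to –33 °C; evaporation of NH3; then 1 M aq. HCl, THF, 0 °C
Reagents that add atoms: water, O
Why: Birch reduction of the pyridine gives the 1,4-dihydropyridine, a cyclic bis-enamine that aqueous acid hydrolyses at both C–N bonds to the 1,5-diketone and ammonia; isolated trisubstituted alkenes are not reduced by sodium in ammonia, and the mild cold hydrolysis should leave the diketone uncyclised.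

**Step 4**
Reactants: 7 4-GG-heptane-2,6-dione
Product: 9 (5R)-3-methyl-5-GG-cyclohex-2-en-1-one, via ketol 8 (not isolated)
Conditions: 9-amino-9-deoxy-epi-quinidine (20 mol%), AcOH (60 mol%), toluene, –15 °C to rt
Reagents that add atoms: none
Why: Enamine-mediated desymmetrising intramolecular aldol condensation of a 4-substituted heptane-2,6-dione: the chiral primary amine condenses with one of the two enantiotopic acetyl groups, its enamine carbon adds to the other ketone through a chair transition state with the C5 substituent equatorial while the protonated quinuclidine holds the acceptor carbonyl, which sets C5 as R, and loss of water from ketol 8 gives the enone.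

**Step 5**
Reactants: 9 (5R)-3-methyl-5-GG-cyclohex-2-en-1-one
Product: 10 (5S)-3-methyl-5-GG-cyclohexa-1,3-dien-1-yl trifluoromethanesulfonate
Conditions: Tf2O, 2,6-di-tert-butyl-4-methylpyridine, CH2Cl2, 0 °C to rt
Reagents that add atoms: trifluoromethanesulfonic anhydride, O=S(=O)(OS(=O)(=O)C(F)(F)F)C(F)(F)F
Why: O-Triflation of the enone gives an oxygen-stabilised allyl cation that loses the C4 proton to the hindered pyridine, which should give the through-conjugated homoannular dienyl triflate (the thermodynamic isomer, as with steroidal 4-en-3-ones) without touching C5.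

**Step 6**
Reactants: 10 (5S)-3-methyl-5-GG-cyclohexa-1,3-dien-1-yl trifluoromethanesulfonate
Product: 11 (5R)-3-methyl-5-GG-cyclohexa-1,3-diene (alkenes C1=C2 and C3=C4)
Conditions: Pd(OAc)2 (5 mol%), PPh3 (10 mol%), HCO2H, Bu3N, DMF, 50 °C
Reagents that add atoms: none
Why: Palladium-catalysed formate reduction of an enol triflate: zerovalent palladium inserts into the C–OTf bond, formate exchanges for triflate and loses CO2, and reductive elimination of the palladium hydride gives the C1–H bond, the moderate temperature keeping the diene from 1,5-hydrogen shifts that would erase C5.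

**Step 7**
Reactants: 11 (5R)-3-methyl-5-GG-cyclohexa-1,3-diene
Product: 12 (1R,4S,5S)-3-methyl-5-GG-cyclohex-2-ene-1,4-diyl diacetate (both acetoxy groups cis to the chain)
Conditions: Pd(OAc)2 (5 mol%), LiCl (20 mol%), LiOAc·2H2O, p-benzoquinone (20 mol%), MnO2, AcOH/pentane, rt, slow addition of 11
Reagents that add atoms: acetic acid, CC(=O)O; lithium acetate, CC(=O)[O-].[Li+] (one acetate pool)
Why: Divalent palladium binds the s-cis C1=C2–C3=C4 diene, a far better ligand than the isolated trisubstituted chain alkenes, on the face away from the C5 substituent, and acetate adds from outside, anti to the metal, at the unhindered C1 terminus to give a C2–C3–C4 π-allyl complex; chloride on palladium blocks cis-migration of a bound acetate, so the second acetate also attacks from outside at C4, and the zerovalent palladium released is reoxidised by benzoquinone, which MnO2 regenerates so that little free quinone is present to undergo Diels–Alder addition with the diene. The closest known reaction type is the chloride-mediated palladium-catalysed cis-1,4-diacetoxylation of cyclohexa-1,3-dienes. No ring is closed; the C1–O and C4–O bonds are formed and the C2=C3 alkene is left between them. Both new stereocentres, C1 and C4, are controlled by the C5 centre through the facial choice of palladium: each acetate arrives anti to the metal and therefore on the face that carries the side chain, which gives the 4,5-cis relation of the target. The step needs reaction at the diene and not at the chain alkenes (secured by chelating diene coordination), 1,4- and not 1,2-addition (the C1 acetate disfavours attack at the neighbouring C2 of the cyclic π-allyl) and palladium anti to the C5 chain; the outside attack at C4, flanked by the C3 methyl and the cis C5 chain, is the point of risk.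

**Step 8**
Reactants: 12 (1R,4S,5S)-3-methyl-5-GG-cyclohex-2-ene-1,4-diyl diacetate
Product: 13 (1R,4S,5S)-3-methyl-5-GG-cyclohex-2-ene-1,4-diol
Conditions: K2CO3, MeOH, rt
Reagents that add atoms: none
Why: Base-catalysed transesterification (methanolysis) of both allylic acetates under conditions that touch neither the stereocentres nor the polyene.

**Step 9**
Reactants: 13 (1R,4S,5S)-3-methyl-5-GG-cyclohex-2-ene-1,4-diol
Product: 14 (4S,5S)-4-hydroxy-3-methyl-5-GG-cyclohex-2-en-1-one (target)
Conditions: activated MnO2, CH2Cl2, rt
Reagents that add atoms: none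
Why: Allylic oxidation with MnO2 should take the C1 carbinol, which is unhindered and, in the half-chair with the C5 chain equatorial, has its C–H bond pseudo-axial and aligned with the alkene π system, in preference to the C4 carbinol, which is flanked by the C3 methyl and the C5 chain and has a pseudo-equatorial C–H; once the enone is formed the C4 hydroxyl is allylic only to an electron-poor alkene and should not be oxidised further, so C4 and C5 remain as set.

**Compound list**
1 | (2E,6E,10E)-geranylgeraniol | CC(C)=CCC/C(C)=C/CC/C(C)=C/CC/C(C)=C/CO | starting material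
2 | (2E,6E,10E)-geranylgeranyl bromide | CC(C)=CCC/C(C)=C/CC/C(C)=C/CC/C(C)=C/CBr | intermediate
3 | 4-bromo-2,6-dimethylpyridine | Cc1cc(Br)cc(C)n1 | starting material
4 | (2,6-dimethylpyridin-4-yl)magnesium chloride | Cc1cc([Mg]Cl)cc(C)n1 | intermediate
5 | 2,6-dimethyl-4-GG-pyridine | CC(C)=CCC/C(C)=C/CC/C(C)=C/CC/C(C)=C/Cc1cc(C)nc(C)c1 | intermediate
6 | 2,6-dimethyl-4-GG-1,4-dihydropyridine | CC(C)=CCC/C(C)=C/CC/C(C)=C/CC/C(C)=C/CC1C=C(C)NC(C)=C1 | intermediate
7 | 4-GG-heptane-2,6-dione | CC(C)=CCC/C(C)=C/CC/C(C)=C/CC/C(C)=C/CC(CC(C)=O)CC(C)=O | intermediate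
8 | (5R)-3-hydroxy-3-methyl-5-GG-cyclohexan-1-one (C3 epimers) | CC(C)=CCC/C(C)=C/CC/C(C)=C/CC/C(C)=C/C[C@H]1CC(=O)CC(C)(O)C1 | intermediate
9 | (5R)-3-methyl-5-GG-cyclohex-2-en-1-one | CC(C)=CCC/C(C)=C/CC/C(C)=C/CC/C(C)=C/C[C@H]1CC(=O)C=C(C)C1 | intermediate
10 | (5S)-3-methyl-5-GG-cyclohexa-1,3-dien-1-yl trifluoromethanesulfonate | CC(C)=CCC/C(C)=C/CC/C(C)=C/CC/C(C)=C/C[C@H]1CC(OS(=O)(=O)C(F)(F)F)=CC(C)=C1 | intermediate
11 | (5R)-3-methyl-5-GG-cyclohexa-1,3-diene | CC(C)=CCC/C(C)=C/CC/C(C)=C/CC/C(C)=C/C[C@H]1CC=CC(C)=C1 | intermediate
12 | (1R,4S,5S)-3-methyl-5-GG-cyclohex-2-ene-1,4-diyl diacetate | CC(C)=CCC/C(C)=C/CC/C(C)=C/CC/C(C)=C/C[C@H]1C[C@@H](OC(C)=O)C=C(C)[C@H]1OC(C)=O | intermediate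
13 | (1R,4S,5S)-3-methyl-5-GG-cyclohex-2-ene-1,4-diol | CC(C)=CCC/C(C)=C/CC/C(C)=C/CC/C(C)=C/C[C@H]1C[C@@H](O)C=C(C)[C@H]1O | intermediate
14 | (4S,5S)-4-hydroxy-3-methyl-5-GG-cyclohex-2-en-1-one (CNP0277821.1) | CC(C)=CCC/C(C)=C/CC/C(C)=C/CC/C(C)=C/C[C@H]1CC(=O)C=C(C)[C@H]1O | target

**Step count**
Total steps: 9. Longest linear sequence: 9 steps (from 1; compound 3 enters at step 2).

**Steps most likely to fail**

1. Step 7. The outside attack of acetate at the hindered C4 terminus may be too slow. Attack at C2 (1,2-addition), cis-migration of acetate from palladium (trans product) or Diels–Alder consumption of the diene by the quinone could then take over. The fallback sets out from 9 and comes back at 14, forming the C4–O bond by electrophilic oxidation and correcting its configuration by inversion. Enone 9 is silylated under equilibrating conditions (TMSCl, Et3N, DMF, 80 °C) to the through-conjugated trimethylsilyl dienol ether F1. Vinylogous Rubottom oxidation (mCPBA, 1 equiv, NaHCO3, CH2Cl2, –40 °C, dilute acid work-up) should attack the electron-rich C3=C4 bond anti to the C5 chain, faster than the isolated chain alkenes, and give the trans γ-hydroxy enone F2, the C4 epimer of the target. Mitsunobu inversion (4-nitrobenzoic acid, PPh3, DIAD, THF, 0 °C) should give the cis 4-nitrobenzoate F3. Methanolysis (K2CO3, MeOH, 0 °C) then gives 14.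

2. Step 5. Proton loss from the C3 methyl group or from C6 in place of C4 during triflation would give exocyclic or cross-conjugated dienyl triflates, and triflic acid that escapes the base could start cyclisation of the polyene. The fallback sets out from 9 and comes back at 11, removing the C1 oxygen by a sigmatropic 1,4-dehydration that cannot place an alkene toward C6. Luche reduction (NaBH4, CeCl3·7H2O, MeOH, 0 °C) gives the allylic alcohol F4 as a mixture of C1 epimers. Treatment with 2,4-dinitrobenzenesulfenyl chloride and Et3N (CH2Cl2, 0 °C) gives the allylic sulfenate F5. This equilibrates by [2,3]-shift (the Mislow–Evans equilibrium) with the tertiary C3 allylic sulfoxide F6. Warming (1,2-dichloroethane, 60 °C) should cause syn-elimination of the sulfenic acid toward C4 and give diene 11.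

3. Step 9. Discrimination between the two allylic carbinols by MnO2 may be insufficient, leading to oxidation at C4 or to the ene-dione. The fallback sets out from 12 and comes back at 14, differentiating the two oxygens at the ester stage. Lipase-mediated hydrolysis (Candida antarctica lipase B, pH 7 phosphate buffer/acetone, rt) should cleave only the unhindered C1 acetate and give the C4 monoacetate F7. Oxidation of the free C1 alcohol (Dess–Martin periodinane, NaHCO3, CH2Cl2, 0 °C) gives the 4-acetoxy enone F8. Methanolysis (K2CO3, MeOH, 0 °C) gives 14.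

**Further compounds**
F1 | step 7 | (5S)-3-methyl-5-GG-1-(trimethylsilyloxy)cyclohexa-1,3-diene | CC(C)=CCC/C(C)=C/CC/C(C)=C/CC/C(C)=C/C[C@H]1CC(O[Si](C)(C)C)=CC(C)=C1
F2 | step 7 | (4R,5S)-4-hydroxy-3-methyl-5-GG-cyclohex-2-en-1-one (trans) | CC(C)=CCC/C(C)=C/CC/C(C)=C/CC/C(C)=C/C[C@H]1CC(=O)C=C(C)[C@@H]1O
F3 | step 7 | (4S,5S)-3-methyl-1-oxo-5-GG-cyclohex-2-en-4-yl 4-nitrobenzoate (cis) | CC(C)=CCC/C(C)=C/CC/C(C)=C/CC/C(C)=C/C[C@H]1CC(=O)C=C(C)[C@H]1OC(=O)c2ccc(cc2)[N+](=O)[O-]
F4 | step 5 | (5R)-3-methyl-5-GG-cyclohex-2-en-1-ol (C1 epimers) | CC(C)=CCC/C(C)=C/CC/C(C)=C/CC/C(C)=C/C[C@H]1CC(O)C=C(C)C1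
F5 | step 5 | (5R)-3-methyl-5-GG-cyclohex-2-en-1-yl 2,4-dinitrobenzenesulfenate | CC(C)=CCC/C(C)=C/CC/C(C)=C/CC/C(C)=C/C[C@H]1CC(OSc2ccc(cc2[N+](=O)[O-])[N+](=O)[O-])C=C(C)C1
F6 | step 5 | 3-(2,4-dinitrophenylsulfinyl)-3-methyl-5-GG-cyclohex-1-ene (C5 as in 9) | CC(C)=CCC/C(C)=C/CC/C(C)=C/CC/C(C)=C/C[C@H]1CC=CC(C)(S(=O)c2ccc(cc2[N+](=O)[O-])[N+](=O)[O-])C1
F7 | step 9 | (1R,4S,5S)-1-hydroxy-3-methyl-5-GG-cyclohex-2-en-4-yl acetate | CC(C)=CCC/C(C)=C/CC/C(C)=C/CC/C(C)=C/C[C@H]1C[C@@H](O)C=C(C)[C@H]1OC(C)=O
F8 | step 9 | (4S,5S)-3-methyl-1-oxo-5-GG-cyclohex-2-en-4-yl acetate | CC(C)=CCC/C(C)=C/CC/C(C)=C/CC/C(C)=C/C[C@H]1CC(=O)C=C(C)[C@H]1OC(C)=O
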